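**Retrosynthetic overview**
1. The target is guibourtinidol-(4β→6)-fisetinidol. The interflavan C4–C6 bond is made last but one, by acid-catalysed Friedel–Crafts coupling of a 4-methoxy-guibourtinidol with a fisetinidol (B-ring benzyl ethers), followed by hydrogenolysis.
2. Ring C of each flavan-3-ol comes from a trans-2-aryl-3-(hydroxymethyl)-2,3-dihydrobenzofuran-6-ol by ring expansion (1,2-aryl shift through a phenonium ion; OH enters C3 with inversion).
3. Each dihydrobenzofuran comes from 5-exo para-C-alkylation of a resorcinol mono-ether phenoxide by a terminal epoxide; the ether comes from resorcinol and a trans-3-aryl-2-(chloromethyl)oxirane.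
4. The oxiranes come from asymmetric organocatalytic epoxidation, reduction and chlorination of (E)-cinnamaldehydes, made by Heck arylation of acrolein with O-benzylated 4-iodocatechol and 4-iodophenol.
5. Ring order: rings A (resorcinol) and B (catechol, 4-iodophenol) are bought; in each half the five-membered O-ring is closed first and then enlarged to ring C; the halves are joined last.

Assumption: the SMILES is read as (2R,3S,4S) in the upper unit (2,3-trans, 3,4-cis) and (2R,3S) in the lower unit.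

**Route**

Step 1
Reactants: 1 catechol
Product: 2 1,2-bis(benzyloxy)benzene
Conditions: BnBr (2.2 equiv), K2CO3, DMF, 60 °C
Reagents that add atoms: benzyl bromide BrCc1ccccc1
Why: Williamson ether synthesis masks the catechol against palladium, peroxide, base and DDQ until the final hydrogenolysis; no stereocentre.

Step 2
Reactants: 2 1,2-bis(benzyloxy)benzene
Product: 3 1,2-bis(benzyloxy)-4-iodobenzene
Conditions: N-iodosuccinimide, CF3CO2H (cat.), CH3CN, 25 °C
Reagents that add atoms: N-iodosuccinimide O=C1CCC(=O)N1I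
Why: Electrophilic aromatic iodination goes para to one benzyloxy group, the only unhindered activated position.

Step 3
Reactants: 3 1,2-bis(benzyloxy)-4-iodobenzene; 4 acrolein
Product: 5 (E)-3-[3,4-bis(benzyloxy)phenyl]prop-2-enal
Conditions: Pd(OAc)2 (3 mol%), (n-C4H9)4NCl, NaHCO3, DMF, 50 °C
Reagents that add atoms: none
Why: Jeffery-type Mizoroki–Heck arylation of acrolein (syn-carbopalladation, syn-β-hydride elimination) gives the (E)-enal.

Step 4
Reactants: 5 (E)-3-[3,4-bis(benzyloxy)phenyl]prop-2-enal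
Product: 7 [(2S,3S)-3-[3,4-bis(benzyloxy)phenyl]oxiran-2-yl]methanol, via epoxy aldehyde 6 (not isolated)
Conditions: 35% aq. H2O2, (R)-2-{bis[3,5-bis(trifluoromethyl)phenyl][(trimethylsilyl)oxy]methyl}pyrrolidine (10 mol%), CH2Cl2, 25 °C; then NaBH4, CH3OH, 0 °C
Reagents that add atoms: hydrogen peroxide OO
Why: Jørgensen iminium-activated nucleophilic epoxidation (asymmetric Weitz–Scheffer type) with the catalyst enantiomer that gives the trans-(2R,3S)-epoxy aldehyde sets both epoxide centres, and in-situ NaBH4 reduction of the labile aldehyde leaves them untouched (C2 becomes S by priority only).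

Step 5
Reactants: 7 [(2S,3S)-3-[3,4-bis(benzyloxy)phenyl]oxiran-2-yl]methanol
Product: 8 (2R,3S)-3-[3,4-bis(benzyloxy)phenyl]-2-(chloromethyl)oxirane
Conditions: PPh3, N-chlorosuccinimide, CH2Cl2, 0 → 25 °C
Reagents that add atoms: N-chlorosuccinimide O=C1CCC(=O)N1Cl
Why: Appel-type chlorination of the primary alcohol (SN2 at CH2 via the alkoxyphosphonium salt) leaves the epoxide centres untouched (C2 becomes R by priority only) and gives a leaving group poorer than the activated benzylic epoxide.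

Step 6
Reactants: 8 (2R,3S)-3-[3,4-bis(benzyloxy)phenyl]-2-(chloromethyl)oxirane; 9 resorcinol
Product: 11 3-{(R)-[3,4-bis(benzyloxy)phenyl][(2S)-oxiran-2-yl]methoxy}phenol, via chlorohydrin 10 (not isolated)
Conditions: 9 (3 equiv), K2CO3, DMF, 45 °C
Reagents that add atoms: none
Why: The phenoxide opens the epoxide at the benzylic carbon with inversion (SN2, fixing the aryl ether centre as R), and the alkoxide then displaces chloride (epichlorohydrin-type epoxide relocation, retention at the carbinol carbon); excess resorcinol secures mono-O-alkylation.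

Step 7
Reactants: 11 3-{(R)-[3,4-bis(benzyloxy)phenyl][(2S)-oxiran-2-yl]methoxy}phenol
Product: 12 (2S,3R)-2-[3,4-bis(benzyloxy)phenyl]-3-(hydroxymethyl)-2,3-dihydro-1-benzofuran-6-ol
Conditions: K2CO3, CF3CH2OH–H2O (4:1), 0.02 M, 70 °C
Reagents that add atoms: none
Why: Intramolecular para-C-alkylation of the phenoxide by the epoxide (Winstein-type aryl participation, 5-exo-tet; O-alkylation is geometrically impossible and the carbon between the two oxygens is hindered) opens the inner epoxide carbon with inversion, which sets C3 as R and gives the trans-dihydrobenzofuran with C2 carried over.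

Step 8
Reactants: 12 (2S,3R)-2-[3,4-bis(benzyloxy)phenyl]-3-(hydroxymethyl)-2,3-dihydro-1-benzofuran-6-ol
Product: 14 (2R,3S)-2-[3,4-bis(benzyloxy)phenyl]-3,4-dihydro-2H-chromene-3,7-diol, via bromide 13 (not isolated)
Conditions: CBr4, PPh3, CH2Cl2, 0 °C; then Ag2CO3, (CF3)2CHOH–H2O (4:1), 0 → 25 °C
Reagents that add atoms: carbon tetrabromide BrC(Br)(Br)Br (bromine of 13); water O (hydroxyl oxygen of 14)
Why: Proposed new method: the primary bromide ionises with participation of the benzo ring (para-OH and ortho-O1 make C3a a strong neighbouring group) to a spiro-cyclopropane phenonium ion, which water opens at the ring-fusion carbon C3 (secondary, and the bond whose cleavage relieves the bicyclic strain), so the aryl carbon shifts from C3 to the former CH2 (1,2-aryl shift, five- to six-membered ring) and OH enters C3 with inversion, turning the (2S,3R)-trans-dihydrobenzofuran stereospecifically into the (2R,3S)-2,3-trans-flavan-3-ol (C2 untouched, C3 set here); the closest known reaction types are Winstein aryl-assisted (phenonium) solvolysis of 2-arylethyl halides, the Cossy ring expansion of prolinols to 3-hydroxypiperidines through bicyclic aziridinium ions, and the radical neophyl enlargement of dihydrobenzofuran-3-ylmethyl radicals.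

Step 9
Reactants: 15 4-iodophenol
Product: 16 1-(benzyloxy)-4-iodobenzene
Conditions: BnBr, K2CO3, acetone, 56 °C
Reagents that add atoms: benzyl bromide BrCc1ccccc1
Why: Williamson ether synthesis protects the B-ring phenol so that no B-ring quinone methide can form later.

Step 10
Reactants: 16 1-(benzyloxy)-4-iodobenzene; 4 acrolein
Product: 17 (E)-3-[4-(benzyloxy)phenyl]prop-2-enal
Conditions: Pd(OAc)2 (3 mol%), (n-C4H9)4NCl, NaHCO3, DMF, 50 °C
Reagents that add atoms: none
Why: Jeffery-type Mizoroki–Heck arylation of acrolein gives the (E)-enal as in step 3.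

Step 11
Reactants: 17 (E)-3-[4-(benzyloxy)phenyl]prop-2-enal
Product: 19 [(2S,3S)-3-[4-(benzyloxy)phenyl]oxiran-2-yl]methanol, via epoxy aldehyde 18 (not isolated)
Conditions: 35% aq. H2O2, (R)-2-{bis[3,5-bis(trifluoromethyl)phenyl][(trimethylsilyl)oxy]methyl}pyrrolidine (10 mol%), CH2Cl2, 25 °C; then NaBH4, CH3OH, 0 °C
Reagents that add atoms: hydrogen peroxide OO
Why: Jørgensen asymmetric epoxidation sets both epoxide centres (trans, (2R,3S) in the aldehyde) and NaBH4 reduces the aldehyde in situ, as in step 4.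

Step 12
Reactants: 19 [(2S,3S)-3-[4-(benzyloxy)phenyl]oxiran-2-yl]methanol
Product: 20 (2R,3S)-3-[4-(benzyloxy)phenyl]-2-(chloromethyl)oxirane
Conditions: PPh3, N-chlorosuccinimide, CH2Cl2, 0 → 25 °C
Reagents that add atoms: N-chlorosuccinimide O=C1CCC(=O)N1Cl
Why: Appel-type chlorination at the primary carbon leaves both stereocentres untouched, as in step 5.

Step 13
Reactants: 20 (2R,3S)-3-[4-(benzyloxy)phenyl]-2-(chloromethyl)oxirane; 9 resorcinol
Product: 22 3-{(R)-[4-(benzyloxy)phenyl][(2S)-oxiran-2-yl]methoxy}phenol, via chlorohydrin 21 (not isolated)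
Conditions: 9 (3 equiv), K2CO3, DMF, 45 °C
Reagents that add atoms: none
Why: SN2 opening of the benzylic epoxide carbon by the phenoxide (inversion) and closure of the alkoxide onto CH2Cl give the terminal epoxide, as in step 6.

Step 14
Reactants: 22 3-{(R)-[4-(benzyloxy)phenyl][(2S)-oxiran-2-yl]methoxy}phenol
Product: 23 (2S,3R)-2-[4-(benzyloxy)phenyl]-3-(hydroxymethyl)-2,3-dihydro-1-benzofuran-6-ol
Conditions: K2CO3, CF3CH2OH–H2O (4:1), 0.02 M, 70 °C
Reagents that add atoms: none
Why: Phenoxide para-C-alkylation (5-exo-tet epoxide opening with inversion) sets C3 and gives the trans-dihydrobenzofuran, as in step 7.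

Step 15
Reactants: 23 (2S,3R)-2-[4-(benzyloxy)phenyl]-3-(hydroxymethyl)-2,3-dihydro-1-benzofuran-6-ol
Product: 25 (2R,3S)-2-[4-(benzyloxy)phenyl]-3,4-dihydro-2H-chromene-3,7-diol, via bromide 24 (not isolated)
Conditions: CBr4, PPh3, CH2Cl2, 0 °C; then Ag2CO3, (CF3)2CHOH–H2O (4:1), 0 → 25 °C
Reagents that add atoms: carbon tetrabromide BrC(Br)(Br)Br (bromine of 24); water O (hydroxyl oxygen of 25)
Why: Proposed new method: the same phenonium-mediated 1,2-aryl shift as in step 8 (aryl-assisted ionisation of the primary bromide, water opening the spiro-cyclopropane at C3 with inversion) enlarges the five-membered ring to ring C and sets C3 as S with C2 unchanged; the closest known reaction types are Winstein phenonium solvolysis and the Cossy prolinol ring expansion.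

Step 16
Reactants: 25 (2R,3S)-2-[4-(benzyloxy)phenyl]-3,4-dihydro-2H-chromene-3,7-diol
Product: 26 (2R,3S)-2-[4-(benzyloxy)phenyl]-4-methoxy-3,4-dihydro-2H-chromene-3,7-diol (both C4 epimers)
Conditions: DDQ (1.05 equiv), CH3OH–CH2Cl2 (1:4), 0 °C
Reagents that add atoms: methanol CO
Why: DDQ dehydrogenation of a para-alkylphenol (Becker-type benzylic oxidation) turns the 7-OH phenol into the para-quinone methide at C4, which adds methanol; the benzyl ether and C2/C3 are untouched and both C4 epimers give the same cation in step 17.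

Step 17
Reactants: 26 (2R,3S)-2-[4-(benzyloxy)phenyl]-4-methoxy-3,4-dihydro-2H-chromene-3,7-diol; 14 (2R,3S)-2-[3,4-bis(benzyloxy)phenyl]-3,4-dihydro-2H-chromene-3,7-diol
Product: 27 (2R,3S,4S)-2-[4-(benzyloxy)phenyl]-4-[(2R,3S)-2-[3,4-bis(benzyloxy)phenyl]-3,7-dihydroxy-3,4-dihydro-2H-chromen-6-yl]-3,4-dihydro-2H-chromene-3,7-diol
Conditions: 14 (4 equiv), TsOH·H2O (10 mol%), 1,4-dioxane, 25 °C
Reagents that add atoms: none
Why: Acid-catalysed ionisation of the 4-methoxy group to the para-hydroxy-stabilised benzylic cation and Friedel–Crafts capture by C6 of 14 (biomimetic flavan-4-yl condensation; C6 is the unhindered position ortho to the 7-OH) sets C4, attack syn to the 3-OH giving the 3,4-cis (4S) isomer 27, which forms beside its 4R epimer (my estimate for a 5-deoxy 2,3-trans cation is about 2:3, so 27 is probably the minor isomer) and is separated by chromatography while excess 14 is recovered.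

Step 18
Reactants: 27 (2R,3S,4S)-2-[4-(benzyloxy)phenyl]-4-[(2R,3S)-2-[3,4-bis(benzyloxy)phenyl]-3,7-dihydroxy-3,4-dihydro-2H-chromen-6-yl]-3,4-dihydro-2H-chromene-3,7-diol
Product: 28 (2R,3S,4S)-4-[(2R,3S)-2-(3,4-dihydroxyphenyl)-3,7-dihydroxy-3,4-dihydro-2H-chromen-6-yl]-2-(4-hydroxyphenyl)-3,4-dihydro-2H-chromene-3,7-diol
Conditions: H2 (1 atm), Pd(OH)2 on carbon, THF–CH3OH, 25 °C
Reagents that add atoms: none
Why: Hydrogenolysis removes the three benzyl ethers; the benzylic C2–O1 and C4–aryl bonds of flavan dimers survive these conditions and no stereocentre is touched.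

**Compound list**
1 | catechol | Oc1ccccc1O | starting material
2 | 1,2-bis(benzyloxy)benzene | c1ccc(COc2ccccc2OCc2ccccc2)cc1 | intermediate
3 | 1,2-bis(benzyloxy)-4-iodobenzene | Ic1ccc(OCc2ccccc2)c(OCc2ccccc2)c1 | intermediate
4 | acrolein | C=CC=O | starting material
5 | (E)-3-[3,4-bis(benzyloxy)phenyl]prop-2-enal | O=C/C=C/c1ccc(OCc2ccccc2)c(OCc2ccccc2)c1 | intermediate
6 | (2R,3S)-3-[3,4-bis(benzyloxy)phenyl]oxirane-2-carbaldehyde | O=C[C@@H]1O[C@H]1c1ccc(OCc2ccccc2)c(OCc2ccccc2)c1 | intermediate (not isolated)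
7 | [(2S,3S)-3-[3,4-bis(benzyloxy)phenyl]oxiran-2-yl]methanol | OC[C@@H]1O[C@H]1c1ccc(OCc2ccccc2)c(OCc2ccccc2)c1 | intermediate
8 | (2R,3S)-3-[3,4-bis(benzyloxy)phenyl]-2-(chloromethyl)oxirane | ClC[C@@H]1O[C@H]1c1ccc(OCc2ccccc2)c(OCc2ccccc2)c1 | intermediate
9 | resorcinol | Oc1cccc(O)c1 | starting material
10 | 3-{[(1R,2R)-1-[3,4-bis(benzyloxy)phenyl]-3-chloro-2-hydroxypropyl]oxy}phenol | Oc1cccc(O[C@H](c2ccc(OCc3ccccc3)c(OCc3ccccc3)c2)[C@@H](O)CCl)c1 | intermediate (not isolated)
11 | 3-{(R)-[3,4-bis(benzyloxy)phenyl][(2S)-oxiran-2-yl]methoxy}phenol | Oc1cccc(O[C@H](c2ccc(OCc3ccccc3)c(OCc3ccccc3)c2)[C@@H]2CO2)c1 | intermediate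
12 | (2S,3R)-2-[3,4-bis(benzyloxy)phenyl]-3-(hydroxymethyl)-2,3-dihydro-1-benzofuran-6-ol | OC[C@@H]1[C@@H](c2ccc(OCc3ccccc3)c(OCc3ccccc3)c2)Oc2cc(O)ccc21 | intermediate
13 | (2S,3S)-2-[3,4-bis(benzyloxy)phenyl]-3-(bromomethyl)-2,3-dihydro-1-benzofuran-6-ol | BrC[C@@H]1[C@@H](c2ccc(OCc3ccccc3)c(OCc3ccccc3)c2)Oc2cc(O)ccc21 | intermediate (not isolated)
14 | (2R,3S)-2-[3,4-bis(benzyloxy)phenyl]-3,4-dihydro-2H-chromene-3,7-diol (3',4'-di-O-benzylfisetinidol) | O[C@H]1Cc2ccc(O)cc2O[C@@H]1c1ccc(OCc2ccccc2)c(OCc2ccccc2)c1 | intermediate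
15 | 4-iodophenol | Oc1ccc(I)cc1 | starting material
16 | 1-(benzyloxy)-4-iodobenzene | Ic1ccc(OCc2ccccc2)cc1 | intermediate
17 | (E)-3-[4-(benzyloxy)phenyl]prop-2-enal | O=C/C=C/c1ccc(OCc2ccccc2)cc1 | intermediate
18 | (2R,3S)-3-[4-(benzyloxy)phenyl]oxirane-2-carbaldehyde | O=C[C@@H]1O[C@H]1c1ccc(OCc2ccccc2)cc1 | intermediate (not isolated)
19 | [(2S,3S)-3-[4-(benzyloxy)phenyl]oxiran-2-yl]methanol | OC[C@@H]1O[C@H]1c1ccc(OCc2ccccc2)cc1 | intermediate
20 | (2R,3S)-3-[4-(benzyloxy)phenyl]-2-(chloromethyl)oxirane | ClC[C@@H]1O[C@H]1c1ccc(OCc2ccccc2)cc1 | intermediate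
21 | 3-{[(1R,2R)-1-[4-(benzyloxy)phenyl]-3-chloro-2-hydroxypropyl]oxy}phenol | Oc1cccc(O[C@H](c2ccc(OCc3ccccc3)cc2)[C@@H](O)CCl)c1 | intermediate (not isolated)
22 | 3-{(R)-[4-(benzyloxy)phenyl][(2S)-oxiran-2-yl]methoxy}phenol | Oc1cccc(O[C@H](c2ccc(OCc3ccccc3)cc2)[C@@H]2CO2)c1 | intermediate
23 | (2S,3R)-2-[4-(benzyloxy)phenyl]-3-(hydroxymethyl)-2,3-dihydro-1-benzofuran-6-ol | OC[C@@H]1[C@@H](c2ccc(OCc3ccccc3)cc2)Oc2cc(O)ccc21 | intermediate
24 | (2S,3S)-2-[4-(benzyloxy)phenyl]-3-(bromomethyl)-2,3-dihydro-1-benzofuran-6-ol | BrC[C@@H]1[C@@H](c2ccc(OCc3ccccc3)cc2)Oc2cc(O)ccc21 | intermediate (not isolated)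
25 | (2R,3S)-2-[4-(benzyloxy)phenyl]-3,4-dihydro-2H-chromene-3,7-diol (4'-O-benzylguibourtinidol) | O[C@H]1Cc2ccc(O)cc2O[C@@H]1c1ccc(OCc2ccccc2)cc1 | intermediate
26 | (2R,3S)-2-[4-(benzyloxy)phenyl]-4-methoxy-3,4-dihydro-2H-chromene-3,7-diol (both C4 epimers, C4 left open) | O[C@H]1C(OC)c2ccc(O)cc2O[C@@H]1c1ccc(OCc2ccccc2)cc1 | intermediate
27 | (2R,3S,4S)-2-[4-(benzyloxy)phenyl]-4-[(2R,3S)-2-[3,4-bis(benzyloxy)phenyl]-3,7-dihydroxy-3,4-dihydro-2H-chromen-6-yl]-3,4-dihydro-2H-chromene-3,7-diol | c1ccc(COc2ccc([C@H]3Oc4cc(O)ccc4[C@H](c4cc5c(cc4O)O[C@H](c4ccc(OCc6ccccc6)c(OCc6ccccc6)c4)[C@@H](O)C5)[C@@H]3O)cc2)cc1 | intermediate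
28 | (2R,3S,4S)-4-[(2R,3S)-2-(3,4-dihydroxyphenyl)-3,7-dihydroxy-3,4-dihydro-2H-chromen-6-yl]-2-(4-hydroxyphenyl)-3,4-dihydro-2H-chromene-3,7-diol | Oc1ccc([C@H]2Oc3cc(O)ccc3[C@H](c3cc4c(cc3O)O[C@H](c3ccc(O)c(O)c3)[C@@H](O)C4)[C@@H]2O)cc1 | target

**Step count and risks**
Total: 18 steps. Longest linear sequence: 10 steps (steps 1–8, 17, 18).

Step 8 (repeated as step 15), the proposed new ring expansion. Water may attack the CH2 carbon of the phenonium ion and return 12, or the ion may lose a proton. The fallback uses known chemistry and drops the five-membered detour: epoxide 11 is cyclised directly with a Lewis acid (BF3·OEt2, or FeBr3 with AgOSO2CF3, CH2Cl2, −40 °C), the known 6-endo intramolecular Friedel–Crafts epoxy–arene cyclisation of aryl glycidyl ethers. The ring carbon para to the phenol attacks the terminal CH2, the C–O bond of the secondary carbon is kept, and both centres are retained. It sets out from 11 and comes back at 14 (from 22 to 25 in the upper series) and makes no compound outside the list (F0).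

Step 7 (repeated as step 14), the phenoxide para-C-alkylation. The epoxide may hydrolyse or oligomerise before the carbon nucleophile closes the ring. The fallback replaces the phenoxide by an aryllithium. It sets out from 11: para-iodination of the phenol (N-iodosuccinimide, TsOH cat., CH3CN, −10 °C) gives 3-{(R)-[3,4-bis(benzyloxy)phenyl][(2S)-oxiran-2-yl]methoxy}-4-iodophenol F1. NaH, then tert-butyllithium (THF, −78 °C), gives the aryllithium, which opens the epoxide 5-exo (Parham-type anionic cyclisation) and comes back at 12. The upper series runs the same way from 22 through 3-{(R)-[4-(benzyloxy)phenyl][(2S)-oxiran-2-yl]methoxy}-4-iodophenol F2 back to 23.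

Step 17, the interflavan coupling. The 4S (3,4-cis) isomer may be the minor product, and 26 can self-condense. The fallback is a tethered, intramolecular coupling of the kind known to turn 2,3-trans units towards 3,4-cis adducts. It sets out from 14 and 26 and comes back at 28.
- Both phenols are benzylated (BnBr, K2CO3, acetone) to (2R,3S)-7-(benzyloxy)-2-[3,4-bis(benzyloxy)phenyl]-3,4-dihydro-2H-chromen-3-ol F3 and (2R,3S)-7-(benzyloxy)-2-[4-(benzyloxy)phenyl]-4-methoxy-3,4-dihydro-2H-chromen-3-ol F4.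
- F3 with glutaric anhydride (DMAP, pyridine) gives the 3-O-hemiglutarate F5.
- DCC/DMAP esterification of F5 with F4 gives the mixed glutarate diester F6.
- (CH3)3SiOSO2CF3 (cat., CH2Cl2, −20 °C, 2 mM) closes the macrocyclic glutarate of the 4→6 dimer F7; the tether holds the nucleophile on the face of the 3-oxygen.
- LiAlH4 (THF, 0 °C) removes the tether to give the penta-O-benzyl ether of 28 F8, and hydrogenolysis (H2, Pd(OH)2 on carbon) gives 28.

**Further compounds**
F0 | step 8 | none | none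
F1 | step 7 | 3-{(R)-[3,4-bis(benzyloxy)phenyl][(2S)-oxiran-2-yl]methoxy}-4-iodophenol | Oc1ccc(I)c(O[C@H](c2ccc(OCc3ccccc3)c(OCc3ccccc3)c2)[C@@H]2CO2)c1
F2 | step 7 | 3-{(R)-[4-(benzyloxy)phenyl][(2S)-oxiran-2-yl]methoxy}-4-iodophenol | Oc1ccc(I)c(O[C@H](c2ccc(OCc3ccccc3)cc2)[C@@H]2CO2)c1
F3 | step 17 | (2R,3S)-7-(benzyloxy)-2-[3,4-bis(benzyloxy)phenyl]-3,4-dihydro-2H-chromen-3-ol | O[C@H]1Cc2ccc(OCc3ccccc3)cc2O[C@@H]1c1ccc(OCc2ccccc2)c(OCc2ccccc2)c1
F4 | step 17 | (2R,3S)-7-(benzyloxy)-2-[4-(benzyloxy)phenyl]-4-methoxy-3,4-dihydro-2H-chromen-3-ol (both C4 epimers) | O[C@H]1C(OC)c2ccc(OCc3ccccc3)cc2O[C@@H]1c1ccc(OCc2ccccc2)cc1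
F5 | step 17 | 5-{[(2R,3S)-7-(benzyloxy)-2-[3,4-bis(benzyloxy)phenyl]-3,4-dihydro-2H-chromen-3-yl]oxy}-5-oxopentanoic acid | OC(=O)CCCC(=O)O[C@H]1Cc2ccc(OCc3ccccc3)cc2O[C@@H]1c1ccc(OCc2ccccc2)c(OCc2ccccc2)c1
F6 | step 17 | mixed glutarate diester of F4 (3-O) and F3 (3-O) | COC1c2ccc(OCc3ccccc3)cc2O[C@H](c2ccc(OCc3ccccc3)cc2)[C@H]1OC(=O)CCCC(=O)O[C@H]1Cc2ccc(OCc3ccccc3)cc2O[C@@H]1c1ccc(OCc2ccccc2)c(OCc2ccccc2)c1
F7 | step 17 | macrocyclic 3,3'-O-glutarate of the penta-O-benzyl (4→6) dimer, configured as 27 | O=C1CCCC(=O)O[C@H]2Cc3cc([C@H]4c5ccc(OCc6ccccc6)cc5O[C@H](c5ccc(OCc6ccccc6)cc5)[C@H]4O1)c(OCc4ccccc4)cc3O[C@@H]2c2ccc(OCc3ccccc3)c(OCc3ccccc3)c2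
F8 | step 17 | penta-O-benzyl ether of 28 (upper 7 and 4', lower 7, 3' and 4'), configured as 27 | O[C@H]1Cc2cc([C@H]3c4ccc(OCc5ccccc5)cc4O[C@H](c4ccc(OCc5ccccc5)cc4)[C@H]3O)c(OCc3ccccc3)cc2O[C@@H]1c1ccc(OCc2ccccc2)c(OCc2ccccc2)c1
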